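## Retrosynthetic overview

- The strategy rests on the C2–C3 unit of the 2,3-dihydrobenzofuran: C2 carries the 3,4-dimethoxyphenyl ring, C3 carries ring A (the benzofuran benzene ring, through C3a) and CH2OH. Both aryl–carbon bonds (C2–aryl and C3–C3a) are made in one operation across an (E)-3-silyloxypropenyl boronate.
- Disconnections: allylic alcohol from a methyl cinnamate (hydride reduction); O1–C2 from a benzylic alcohol and a MOM-masked phenol (acid, 3,4-dimethoxybenzyl cation); C2–OH from C2–B (oxidation); C2–aryl and C3–C3a by a three-component conjunctive coupling of an alkenyl boronic ester, 3,4-dimethoxyphenyllithium and the ring A triflate.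
- The boron carries the mac diol (cis-1,2-dimethylacenaphthylene-1,2-diol; "B(mac)") and not pinacol, because a β-substituted alkenyl pinacol boronate would be expected to divert to direct Suzuki–Miyaura coupling. Ring A carries the side chain as the acid-stable methyl cinnamate.
- Ring order: both benzene rings are bought; the only ring formed is the dihydrofuran ring (O1–C2), after the key step and with C3 already fixed.

Key step: step 7

Assumption: the enantiomer of the MandyPhos ligand is taken to be the one that leads to (1S,2R)-14; both enantiomers are sold, and if the first coupling shows the opposite sense of induction the other enantiomer is used.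

## Route

Step 1
Reactants: 1 3,4-dihydroxy-5-methoxybenzaldehyde (5-hydroxyvanillin)
Product: 2 3-hydroxy-5-methoxy-4-(methoxymethoxy)benzaldehyde
Conditions: MOMCl (1.0 equiv), K2CO3 (1.0 equiv), acetone, 0 °C to rt
Reagents that add atoms: chloromethyl methyl ether, COCCl
Why: Williamson-type O-alkylation of the monophenoxide, which forms at the 4-hydroxyl because that group is para to the formyl group and the more acidic of the two, so one equivalent of weak base and MOMCl should give the 4-O-MOM ether selectively.

Step 2
Reactants: 2 3-hydroxy-5-methoxy-4-(methoxymethoxy)benzaldehyde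
Product: 3 5-formyl-3-methoxy-2-(methoxymethoxy)phenyl trifluoromethanesulfonate
Conditions: PhNTf2, Et3N, DMAP (cat.), CH2Cl2, rt
Reagents that add atoms: N-phenylbis(trifluoromethanesulfonimide), O=S(=O)(N(c1ccccc1)S(=O)(=O)C(F)(F)F)C(F)(F)F
Why: O-sulfonylation of the remaining phenol with the mild triflyl donor PhNTf2 under amine base is standard aryl triflate formation and leaves the aldehyde and the MOM acetal untouched.

Step 3
Reactants: 3 5-formyl-3-methoxy-2-(methoxymethoxy)phenyl trifluoromethanesulfonate
Product: 4 methyl (E)-3-[3-methoxy-4-(methoxymethoxy)-5-(trifluoromethylsulfonyloxy)phenyl]prop-2-enoate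
Conditions: Ph3P=CHCO2Me, toluene, 60 °C
Reagents that add atoms: methyl (triphenylphosphoranylidene)acetate, COC(=O)C=P(c1ccccc1)(c1ccccc1)c1ccccc1
Why: Wittig olefination with a stabilised ylide should give the (E)-cinnamate, and neither the aryl triflate nor the MOM ether reacts with this weakly nucleophilic ylide.

Step 4
Reactants: 5 propargyl alcohol
Product: 6 tert-butyldimethyl(prop-2-yn-1-yloxy)silane
Conditions: TBSCl, imidazole, CH2Cl2, 0 °C to rt
Reagents that add atoms: tert-butyldimethylsilyl chloride, CC(C)(C)[Si](C)(C)Cl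
Why: Silylation of a primary alcohol with a silyl chloride and imidazole is routine and gives an ether that survives hydroboration, the aryllithium-derived ate complex and the coupling.

Step 5
Reactants: 7 acenaphthoquinone (acenaphthylene-1,2-dione)
Product: 8 cis-1,2-dimethyl-1,2-dihydroacenaphthylene-1,2-diol (mac diol, meso)
Conditions: AlMe3, toluene, 0 °C to rt; aq. potassium sodium tartrate
Reagents that add atoms: trimethylaluminium, C[Al](C)C
Why: Twofold 1,2-addition of methyl from AlMe3 to the 1,2-diketone, the second methyl expected to enter anti to the bulky aluminium alkoxide to give the cis diol, which is the only isomer able to chelate boron and is purified by crystallisation.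

Step 6
Reactants: 6 tert-butyldimethyl(prop-2-yn-1-yloxy)silane, 8 cis-1,2-dimethyl-1,2-dihydroacenaphthylene-1,2-diol
Product: 10 (E)-3-(tert-butyldimethylsilyloxy)prop-1-enyl boronic ester of diol 8 (alkenyl B(mac) ester), via catechol boronate 9 (not isolated)
Conditions: catecholborane, neat, 70 °C; then 8, THF, rt
Reagents that add atoms: catecholborane, B1Oc2ccccc2O1
Why: Uncatalysed syn, anti-Markovnikov hydroboration of the terminal alkyne gives the (E)-alkenyl catechol boronate 9, whose labile ester is exchanged by the chelating ditertiary cis diol 8 (transesterification) to the chromatography-stable B(mac) ester.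

Step 7
Reactants: 11 4-bromo-1,2-dimethoxybenzene (4-bromoveratrole), 10 alkenyl B(mac) ester, 4 methyl (E)-3-[3-methoxy-4-(methoxymethoxy)-5-(trifluoromethylsulfonyloxy)phenyl]prop-2-enoate
Product: 14 methyl (E)-3-{3-[(1S,2R)-3-(tert-butyldimethylsilyloxy)-1-(3,4-dimethoxyphenyl)-1-[B(mac)]propan-2-yl]-5-methoxy-4-(methoxymethoxy)phenyl}prop-2-enoate, via 3,4-dimethoxyphenyllithium 12 (not isolated), via lithium boron ate complex 13 (not isolated)
Conditions: 11, n-BuLi (slightly less than 1 equiv), THF, −78 °C; then 10, −78 °C to rt; evaporate volatiles; then Pd(OAc)2 (3 mol%), MandyPhos ligand 1,1'-bis[bis(4-methoxy-3,5-dimethylphenyl)phosphino]-2,2'-bis[(dimethylamino)(phenyl)methyl]ferrocene (single enantiomer, 3.6 mol%), 4, THF, 60 °C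
Reagents that add atoms: none
Why: Oxidative addition of zerovalent palladium to triflate 4 gives a cationic arylpalladium species (divalent palladium) that binds the alkene of ate complex 13 and triggers a 1,2-metallate shift: the 3,4-dimethoxyphenyl group moves from boron to the boron-bearing carbon anti to palladium, which bonds the CH2OTBS-bearing carbon, and stereoretentive reductive elimination then joins that carbon to ring A. This is the palladium-catalysed enantioselective conjunctive cross-coupling of alkenylboron ate complexes with aryl triflates, in the B(mac) variant known for β-substituted alkenyl partners. No ring is closed. Both new stereocentres are set here: the relative configuration by anti addition of the two aryl groups across the (E)-alkene, the absolute configuration by the alkene face that the chiral bisphosphine on palladium selects. The step needs the metallate shift to beat direct transmetalation (Suzuki–Miyaura coupling), which the hindered mac diol on boron secures, and reductive elimination to beat β-hydride and β-silyloxy elimination, which the wide-bite-angle ferrocenyl bisphosphine secures. Bromine–lithium exchange with n-BuLi leaves 1-bromobutane and no lithium halide, so palladium stays cationic, and the ester, MOM and TBS groups are inert to the ate complex.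

Step 8
Reactants: 14 conjunctive coupling product (benzylic B(mac) ester)
Product: 15 methyl (E)-3-{3-[(1S,2R)-3-(tert-butyldimethylsilyloxy)-1-(3,4-dimethoxyphenyl)-1-hydroxypropan-2-yl]-5-methoxy-4-(methoxymethoxy)phenyl}prop-2-enoate
Conditions: NaBO3·4H2O, THF/H2O (1:1), rt
Reagents that add atoms: sodium perborate, [Na+].[Na+].O[B-]1(O)OO[B-](O)(O)OO1
Why: Boronate oxidation by peroxoborate (1,2-shift of carbon from boron to oxygen) proceeds with retention at C1, and the mildly basic perborate medium should spare the methyl ester, the TBS ether and the MOM acetal.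

Step 9
Reactants: 15 benzylic alcohol
Product: 17 methyl (E)-3-[(2S,3R)-2-(3,4-dimethoxyphenyl)-3-(hydroxymethyl)-7-methoxy-2,3-dihydro-1-benzofuran-5-yl]prop-2-enoate, via phenol diol 16 (not isolated)
Conditions: HCl (conc. aq., 5 equiv), MeOH, 45 °C
Reagents that add atoms: none
Why: Acidic methanolysis removes the MOM acetal and the TBS ether to give phenol 16, the electron-rich benzylic alcohol ionises to the 3,4-dimethoxybenzyl cation (SN1, any benzylic methyl ether forming reversibly), and five-membered ring closure by the phenol oxygen places the aryl group trans to CH2OH on the fixed C3 centre, so C2 is set as S under substrate control whatever the C1 configuration of 15.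

Step 10
Reactants: 17 dihydrobenzofuran methyl cinnamate
Product: 18 hierochin B, (E)-3-[(2S,3R)-2-(3,4-dimethoxyphenyl)-3-(hydroxymethyl)-7-methoxy-2,3-dihydro-1-benzofuran-5-yl]prop-2-en-1-ol
Conditions: i-Bu2AlH (4 equiv), CH2Cl2, −78 °C to −20 °C; aq. potassium sodium tartrate
Reagents that add atoms: none
Why: 1,2-Reduction of the α,β-unsaturated methyl ester by i-Bu2AlH at low temperature should give the (E)-allylic alcohol without touching the alkene or the two stereocentres, the free hydroxyl only consuming one equivalent of hydride.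

## Compound list

1 | 3,4-dihydroxy-5-methoxybenzaldehyde (5-hydroxyvanillin) | COc1cc(C=O)cc(O)c1O | starting material
2 | 3-hydroxy-5-methoxy-4-(methoxymethoxy)benzaldehyde | COCOc1c(O)cc(C=O)cc1OC | intermediate
3 | 5-formyl-3-methoxy-2-(methoxymethoxy)phenyl trifluoromethanesulfonate | COCOc1c(OC)cc(C=O)cc1OS(=O)(=O)C(F)(F)F | intermediate
4 | methyl (E)-3-[3-methoxy-4-(methoxymethoxy)-5-(trifluoromethylsulfonyloxy)phenyl]prop-2-enoate | COCOc1c(OC)cc(/C=C/C(=O)OC)cc1OS(=O)(=O)C(F)(F)F | intermediate
5 | propargyl alcohol | C#CCO | starting material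
6 | tert-butyldimethyl(prop-2-yn-1-yloxy)silane | C#CCO[Si](C)(C)C(C)(C)C | intermediate
7 | acenaphthoquinone | O=C1C(=O)c2cccc3cccc1c23 | starting material
8 | cis-1,2-dimethyl-1,2-dihydroacenaphthylene-1,2-diol (mac diol) | C[C@@]1(O)c2cccc3cccc(c23)[C@]1(C)O | intermediate
9 | 2-[(E)-3-(tert-butyldimethylsilyloxy)prop-1-enyl]-1,3,2-benzodioxaborole (catechol boronate) | CC(C)(C)[Si](C)(C)OC/C=C/B1Oc2ccccc2O1 | intermediate
10 | (E)-3-(tert-butyldimethylsilyloxy)prop-1-enyl boronic ester of diol 8 (alkenyl B(mac) ester) | CC(C)(C)[Si](C)(C)OC/C=C/B1O[C@]2(C)c3cccc4cccc(c34)[C@]2(C)O1 | intermediate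
11 | 4-bromo-1,2-dimethoxybenzene | COc1ccc(Br)cc1OC | starting material
12 | 3,4-dimethoxyphenyllithium | [Li]c1ccc(OC)c(OC)c1 | intermediate
13 | lithium (3,4-dimethoxyphenyl)[(E)-3-(tert-butyldimethylsilyloxy)prop-1-enyl]borate of diol 8 (ate complex, boron configuration not defined) | [Li+].COc1ccc([B-]2(/C=C/CO[Si](C)(C)C(C)(C)C)O[C@]3(C)c4cccc5cccc(c45)[C@]3(C)O2)cc1OC | intermediate
14 | methyl (E)-3-{3-[(1S,2R)-3-(tert-butyldimethylsilyloxy)-1-(3,4-dimethoxyphenyl)-1-[B(mac)]propan-2-yl]-5-methoxy-4-(methoxymethoxy)phenyl}prop-2-enoate | COc1ccc([C@@H](B2O[C@]3(C)c4cccc5cccc(c45)[C@]3(C)O2)[C@@H](CO[Si](C)(C)C(C)(C)C)c2cc(/C=C/C(=O)OC)cc(OC)c2OCOC)cc1OC | intermediate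
15 | methyl (E)-3-{3-[(1S,2R)-3-(tert-butyldimethylsilyloxy)-1-(3,4-dimethoxyphenyl)-1-hydroxypropan-2-yl]-5-methoxy-4-(methoxymethoxy)phenyl}prop-2-enoate | COc1ccc([C@@H](O)[C@@H](CO[Si](C)(C)C(C)(C)C)c2cc(/C=C/C(=O)OC)cc(OC)c2OCOC)cc1OC | intermediate
16 | methyl (E)-3-{3-[(1S,2R)-1-(3,4-dimethoxyphenyl)-1,3-dihydroxypropan-2-yl]-4-hydroxy-5-methoxyphenyl}prop-2-enoate | COc1ccc([C@@H](O)[C@@H](CO)c2cc(/C=C/C(=O)OC)cc(OC)c2O)cc1OC | intermediate
17 | methyl (E)-3-[(2S,3R)-2-(3,4-dimethoxyphenyl)-3-(hydroxymethyl)-7-methoxy-2,3-dihydro-1-benzofuran-5-yl]prop-2-enoate | COc1ccc([C@H]2Oc3c(OC)cc(/C=C/C(=O)OC)cc3[C@@H]2CO)cc1OC | intermediate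
18 | hierochin B | COc1ccc([C@H]2Oc3c(OC)cc(/C=C/CO)cc3[C@@H]2CO)cc1OC | target

## Step count and risks

Total steps: 10. Longest linear sequence: 7 steps (1, 2, 3, 7, 8, 9, 10 from compound 1).

**Step 7 (conjunctive coupling).** Several processes could undermine it:
- direct transmetalation of the ate complex, giving Suzuki–Miyaura coupling in place of the 1,2-shift;
- slow alkene binding at the arylpalladium centre crowded by the ortho MOM ether;
- β-silyloxy or β-hydride elimination from the alkylpalladium intermediate;
- erosion of facial selectivity.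

The fallback sets out from 4 and 10 (with 11 as aryl source) and comes back at 15. Deliberate Suzuki–Miyaura coupling of 4 with 10 (PdCl2(dppf), dppf = 1,1'-bis(diphenylphosphino)ferrocene, K3PO4, THF/H2O, 70 °C) should give methyl (E)-3-{3-[(E)-3-(tert-butyldimethylsilyloxy)prop-1-enyl]-5-methoxy-4-(methoxymethoxy)phenyl}prop-2-enoate F1. Shi epoxidation (the enantiomer of the fructose-derived ketone that gives the (2R,3R) product, KHSO5, K2CO3 buffer, MeCN/dimethoxymethane/water, 0 °C) should oxidise only the electron-rich styrenyl alkene to methyl (E)-3-{3-[(2R,3R)-3-(tert-butyldimethylsilyloxymethyl)oxiran-2-yl]-5-methoxy-4-(methoxymethoxy)phenyl}prop-2-enoate F2. Methylaluminium bis(4-bromo-2,6-di-tert-butylphenoxide) in CH2Cl2 at −78 °C should then promote the known rearrangement of epoxy silyl ethers to β-silyloxy aldehydes (benzylic C–O cleavage with anti 1,2-shift of the silyloxymethyl group, chirality transferred) to give methyl (E)-3-{3-[(2R)-1-(tert-butyldimethylsilyloxy)-3-oxopropan-2-yl]-5-methoxy-4-(methoxymethoxy)phenyl}prop-2-enoate F3. Addition of 3,4-dimethoxyphenylmagnesium bromide (from 11 and Mg, with CeCl3, THF, −78 °C) should give 15 together with its C1 epimer methyl (E)-3-{3-[(1R,2R)-3-(tert-butyldimethylsilyloxy)-1-(3,4-dimethoxyphenyl)-1-hydroxypropan-2-yl]-5-methoxy-4-(methoxymethoxy)phenyl}prop-2-enoate F4. Both enter step 9, which erases C1.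

**Step 9 (deprotection and cyclisation).** The cation could undergo E1 elimination or loss of formaldehyde to a stilbene, ring closure could give incomplete trans selectivity, or MOM-derived electrophiles could alkylate the electron-rich ring.

The fallback sets out from 14 and comes back at 17. It separates deprotection from ionisation. HCl in MeOH at rt should remove MOM and TBS while C1 still carries boron and cannot ionise, giving methyl (E)-3-{3-[(1S,2R)-1-(3,4-dimethoxyphenyl)-3-hydroxy-1-[B(mac)]propan-2-yl]-4-hydroxy-5-methoxyphenyl}prop-2-enoate F5. Oxidation with NaBO3·4H2O (THF/H2O, rt) then gives 16, this time isolated. Ring closure is run as a discrete step with catalytic BF3·OEt2 in CH2Cl2 at −40 °C, free of methanol and formaldehyde equivalents, to give 17.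

**Step 1 (mono-MOM protection).** Alkylation could occur at the 3-hydroxyl or at both hydroxyls (poor regioselectivity with the very reactive MOMCl).

The fallback sets out from 1 and comes back at 3. It reverses the order and uses the dianion. With NaH (2.1 equiv) in DMF at 0 °C the more nucleophilic 3-oxide (not conjugated to the formyl group) should react with PhNTf2 (1.0 equiv) to give 5-formyl-2-hydroxy-3-methoxyphenyl trifluoromethanesulfonate F6. MOMCl and i-Pr2NEt in CH2Cl2 then protect the only remaining hydroxyl to give 3.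

Further compounds
F1 | step 7 | methyl (E)-3-{3-[(E)-3-(tert-butyldimethylsilyloxy)prop-1-enyl]-5-methoxy-4-(methoxymethoxy)phenyl}prop-2-enoate | COCOc1c(OC)cc(/C=C/C(=O)OC)cc1/C=C/CO[Si](C)(C)C(C)(C)C
F2 | step 7 | methyl (E)-3-{3-[(2R,3R)-3-(tert-butyldimethylsilyloxymethyl)oxiran-2-yl]-5-methoxy-4-(methoxymethoxy)phenyl}prop-2-enoate | COCOc1c(OC)cc(/C=C/C(=O)OC)cc1[C@H]1O[C@@H]1CO[Si](C)(C)C(C)(C)C
F3 | step 7 | methyl (E)-3-{3-[(2R)-1-(tert-butyldimethylsilyloxy)-3-oxopropan-2-yl]-5-methoxy-4-(methoxymethoxy)phenyl}prop-2-enoate | O=C[C@@H](CO[Si](C)(C)C(C)(C)C)c1cc(/C=C/C(=O)OC)cc(OC)c1OCOC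
F4 | step 7 | methyl (E)-3-{3-[(1R,2R)-3-(tert-butyldimethylsilyloxy)-1-(3,4-dimethoxyphenyl)-1-hydroxypropan-2-yl]-5-methoxy-4-(methoxymethoxy)phenyl}prop-2-enoate | COc1ccc([C@H](O)[C@@H](CO[Si](C)(C)C(C)(C)C)c2cc(/C=C/C(=O)OC)cc(OC)c2OCOC)cc1OC
F5 | step 9 | methyl (E)-3-{3-[(1S,2R)-1-(3,4-dimethoxyphenyl)-3-hydroxy-1-[B(mac)]propan-2-yl]-4-hydroxy-5-methoxyphenyl}prop-2-enoate | COc1ccc([C@@H](B2O[C@]3(C)c4cccc5cccc(c45)[C@]3(C)O2)[C@@H](CO)c2cc(/C=C/C(=O)OC)cc(OC)c2O)cc1OC
F6 | step 1 | 5-formyl-2-hydroxy-3-methoxyphenyl trifluoromethanesulfonate | O=Cc1cc(OC)c(O)c(OS(=O)(=O)C(F)(F)F)c1
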